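## Retrosynthetic overview

1. The C9 acetate (α′-acetoxylation) and the C1 isobutyrate (acylation) are removed last; the C10 methyl comes from hydroxyl-directed 1,4-methylation of a 1-hydroxyspiro[4.5]deca-6,9-dien-8-one.
2. The spiro centre and the cyclopentane come from dearomatising para-C-alkylation of a phenolate by a primary chloride. This is the only ring that has to be made; the six-membered ring is the m-cresol ring.
3. Key disconnection: the C5–C1 aryl–carbinol bond, made by rhodium-catalysed coupling of an arylboronic acid (three steps from m-cresol) with a C7 chloro-aldehyde. This union also sets C1, which then controls C5, C10 and C9.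
4. The chloro-aldehyde comes from a chloro-diene by ruthenium cross-metathesis with vinyl–B(pin) and oxidation. The diene comes from a new copper-catalysed enantioselective SN2′ isopropenylation of (E)-1,4-dichlorobut-2-ene, which sets C3.

Assumption: the target is the drawn enantiomer, (1R,3S,5R,9R,10S) in spiro[4.5]decane numbering (C1 = isobutyrate carbinol, C3 = isopropenyl carbon, C5 = spiro carbon, C8 = ketone), and this numbering is used for all intermediates.

## Route

Step 1
Reactants: 1 3-methylphenol (m-cresol)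
Product: 2 4-bromo-3-methylphenol
Conditions: NBS (1.0 equiv), MeCN, −10 to 0 °C
Reagents that add atoms: N-bromosuccinimide, O=C1CCC(=O)N1Br
Why: electrophilic aromatic bromination, in which the hydroxyl group directs para to the position that is also ortho to the methyl group; no stereocentre is formed.

Step 2
Reactants: 2 4-bromo-3-methylphenol
Product: 3 (4-bromo-3-methylphenoxy)(tert-butyl)dimethylsilane
Conditions: TBSCl, imidazole, DMF, 23 °C
Reagents that add atoms: tert-butyldimethylsilyl chloride, CC(C)(C)[Si](C)(C)Cl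
Why: O-silylation (silyl ether formation) masks the acidic phenol before lithiation and leaves a group that carbonate can later remove selectively.

Step 3
Reactants: 3 (4-bromo-3-methylphenoxy)(tert-butyl)dimethylsilane
Product: 6 {4-[(tert-butyldimethylsilyl)oxy]-2-methylphenyl}boronic acid, via aryllithium 4 (not isolated), via lithium arylborate 5 (not isolated)
Conditions: n-BuLi, THF, −78 °C; B(OMe)3, −78 to 0 °C; 1 M HCl, 0 °C
Reagents that add atoms: trimethyl borate, COB(OC)OC; water, O
Why: bromine–lithium exchange, electrophilic borylation of the aryllithium and hydrolysis of the borate ester give the boronic acid; no stereocentre is formed.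

Step 4
Reactants: 7 vinylmagnesium bromide
Product: 9 4,4,5,5-tetramethyl-2-vinyl-1,3,2-dioxaborolane, via magnesium vinylborate 8 (not isolated)
Conditions: i-PrOBpin, THF, −78 to 23 °C; HCl (Et2O), 0 °C
Reagents that add atoms: 2-isopropoxy-4,4,5,5-tetramethyl-1,3,2-dioxaborolane, CC(C)OB1OC(C)(C)C(C)(C)O1
Why: Grignard borylation, in which addition to boron gives the ate complex and acidification expels isopropoxide.

Step 5
Reactants: 10 (E)-1,4-dichlorobut-2-ene; 11 isopropenylmagnesium bromide
Product: 12 (S)-3-(chloromethyl)-2-methylpenta-1,4-diene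
Conditions: copper thiophene-2-carboxylate (3 mol %), BINOL-derived bis(1-arylethyl)amine phosphoramidite (3.3 mol %, enantiomer that gives S), CH2Cl2, −78 °C, slow addition of 11 (Et2O)
Reagents that add atoms: none
Why: Proposed new method: copper-catalysed enantioselective SN2′ allylic alkenylation of a symmetric 1,4-dichloride with an alkenyl Grignard reagent, in which the ligated alkenylcuprate adds anti to chloride on one face of the alkene to give a γ-σ-allyl trivalent copper intermediate whose fast C(sp2)–C(sp3) reductive elimination fixes the branched regiochemistry and, under ligand control, the (S) configuration at C3, while the remaining CH2Cl is no longer allylic and survives; the closest known reaction type is the copper/phosphoramidite-catalysed asymmetric allylic alkylation of 1,4-dihalobut-2-enes with alkyl Grignard reagents.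

Step 6
Reactants: 12 (S)-3-(chloromethyl)-2-methylpenta-1,4-diene; 9 4,4,5,5-tetramethyl-2-vinyl-1,3,2-dioxaborolane
Product: 13 2-[(1E,3S)-3-(chloromethyl)-4-methylpenta-1,4-dien-1-yl]-4,4,5,5-tetramethyl-1,3,2-dioxaborolane
Conditions: second-generation Hoveyda–Grubbs catalyst (5 mol %), 9 (2 equiv), CH2Cl2, 40 °C
Reagents that add atoms: none
Why: olefin cross-metathesis, in which the ruthenium alkylidene engages only the monosubstituted vinyl group (the 1,1-disubstituted isopropenyl group is inert) and gives the E-alkenylboronate without touching C3.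

Step 7
Reactants: 13 2-[(1E,3S)-3-(chloromethyl)-4-methylpenta-1,4-dien-1-yl]-4,4,5,5-tetramethyl-1,3,2-dioxaborolane
Product: 14 (S)-3-(chloromethyl)-4-methylpent-4-enal
Conditions: H2O2 (30 % aq.), pH 7 phosphate buffer, THF, 0 to 23 °C
Reagents that add atoms: hydrogen peroxide, OO
Why: oxidation of the alkenylboronate (1,2-shift from boron to oxygen) gives the enol, which tautomerises to the aldehyde under neutral conditions that spare the isopropenyl group, the chloride and C3.

Step 8
Reactants: 6 {4-[(tert-butyldimethylsilyl)oxy]-2-methylphenyl}boronic acid; 14 (S)-3-(chloromethyl)-4-methylpent-4-enal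
Product: 16 tert-butyl{4-[(1R,3S)-1-[(tert-butyldimethylsilyl)oxy]-3-(chloromethyl)-4-methylpent-4-en-1-yl]-3-methylphenoxy}dimethylsilane, via benzylic alcohol 15 (not isolated)
Conditions: [RhCl(C2H4)2]2 (2.5 mol %), chiral spirobiindane monophosphite (5.5 mol %, enantiomer that gives 1R), K3PO4 (0.2 equiv), toluene/H2O (5:1), 23 °C; concentrate; TBSCl, imidazole, DMF, 23 °C
Reagents that add atoms: tert-butyldimethylsilyl chloride, CC(C)(C)[Si](C)(C)Cl
Why: rhodium-catalysed 1,2-addition of an arylboronic acid to an aldehyde (Miyaura-type aryl transfer), in which the aryl–rhodium species inserts the aldehyde on the face chosen by the chiral ligand and so sets C1 as (R) independently of the remote C3 centre; the crude alcohol is then O-silylated.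

Step 9
Reactants: 16 tert-butyl{4-[(1R,3S)-1-[(tert-butyldimethylsilyl)oxy]-3-(chloromethyl)-4-methylpent-4-en-1-yl]-3-methylphenoxy}dimethylsilane
Product: 19 (1R,3S,5R)-1-hydroxy-6-methyl-3-(prop-1-en-2-yl)spiro[4.5]deca-6,9-dien-8-one, via caesium phenolate 17 (not isolated), via silylated dienone 18 (not isolated)
Conditions: Cs2CO3 (3 equiv), NaI (0.2 equiv), DMF/H2O (20:1), 0.01 M, 23 to 60 °C; extractive work-up; HF·pyridine, THF/pyridine, 0 to 23 °C
Reagents that add atoms: none
Why: carbonate cleaves only the aryl silyl ether and the phenolate para carbon displaces the primary chloride (Ar1-5 dearomatising spiro-alkylation), with the C1 silyloxy group on the side of the unsubstituted ortho carbon to avoid A(1,3) strain with the ortho methyl, which sets C5 as (R); buffered fluoride then frees the C1 hydroxyl.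

Step 10
Reactants: 19 (1R,3S,5R)-1-hydroxy-6-methyl-3-(prop-1-en-2-yl)spiro[4.5]deca-6,9-dien-8-one
Product: 21 (1R,3S,5R,10R)-1-hydroxy-6,10-dimethyl-3-(prop-1-en-2-yl)spiro[4.5]dec-6-en-8-one, via aluminium dienolate 20 (not isolated)
Conditions: AlMe3 (3.5 equiv), CH2Cl2, −78 to −40 °C; aq. Rochelle salt
Reagents that add atoms: trimethylaluminium, C[Al](C)C
Why: alkoxide-directed conjugate (1,4-) methylation, in which the C1 aluminium alkoxide delivers methyl through a six-membered transition state to the near, unsubstituted β-carbon C10 on the face of C1 (the β-methylated C6 is remote), which sets C10 with the methyl syn to C1.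

Step 11
Reactants: 21 (1R,3S,5R,10R)-1-hydroxy-6,10-dimethyl-3-(prop-1-en-2-yl)spiro[4.5]dec-6-en-8-one
Product: 22 (1R,3S,5R,10R)-6,10-dimethyl-8-oxo-3-(prop-1-en-2-yl)spiro[4.5]dec-6-en-1-yl 2-methylpropanoate
Conditions: i-PrCOCl (3 equiv), pyridine, DMAP (0.2 equiv), CH2Cl2, 0 to 23 °C
Reagents that add atoms: 2-methylpropanoyl chloride, CC(C)C(Cl)=O
Why: DMAP-catalysed acylation of the hindered secondary alcohol gives the isobutyrate with retention at C1.

Step 12
Reactants: 22 (1R,3S,5R,10R)-6,10-dimethyl-8-oxo-3-(prop-1-en-2-yl)spiro[4.5]dec-6-en-1-yl 2-methylpropanoate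
Product: 23 (1R,3S,5R,9R,10S)-9-acetoxy-6,10-dimethyl-8-oxo-3-(prop-1-en-2-yl)spiro[4.5]dec-6-en-1-yl 2-methylpropanoate (target CNP0229299.1)
Conditions: Mn(OAc)3·2H2O (3 equiv), benzene, reflux (Dean–Stark)
Reagents that add atoms: manganese triacetate, CC(=O)[O-].CC(=O)[O-].CC(=O)[O-].[Mn+3]
Why: manganese triacetate α′-acetoxylation of the enone through the C9 manganese enolate/α-keto radical, with acetate entering anti to the adjacent C10 methyl to give the trans (9R) acetate, which is also the epimerisable, thermodynamically preferred position.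

## Compound list

1 | 3-methylphenol (m-cresol) | Cc1cccc(O)c1 | starting material
2 | 4-bromo-3-methylphenol | Cc1cc(O)ccc1Br | intermediate
3 | (4-bromo-3-methylphenoxy)(tert-butyl)dimethylsilane | Cc1cc(O[Si](C)(C)C(C)(C)C)ccc1Br | intermediate
4 | {4-[(tert-butyldimethylsilyl)oxy]-2-methylphenyl}lithium | [Li]c1ccc(O[Si](C)(C)C(C)(C)C)cc1C | intermediate
5 | lithium {4-[(tert-butyldimethylsilyl)oxy]-2-methylphenyl}trimethoxyborate | [Li+].CO[B-](OC)(OC)c1ccc(O[Si](C)(C)C(C)(C)C)cc1C | intermediate
6 | {4-[(tert-butyldimethylsilyl)oxy]-2-methylphenyl}boronic acid | Cc1cc(O[Si](C)(C)C(C)(C)C)ccc1B(O)O | intermediate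
7 | vinylmagnesium bromide | C=C[Mg]Br | starting material
8 | bromomagnesium isopropoxy(pinacolato)vinylborate | C=C[B-]1(OC(C)C)OC(C)(C)C(C)(C)O1.[Mg+]Br | intermediate
9 | 4,4,5,5-tetramethyl-2-vinyl-1,3,2-dioxaborolane | C=CB1OC(C)(C)C(C)(C)O1 | intermediate
10 | (E)-1,4-dichlorobut-2-ene | ClC/C=C/CCl | starting material
11 | isopropenylmagnesium bromide (prop-1-en-2-ylmagnesium bromide) | C=C(C)[Mg]Br | starting material
12 | (S)-3-(chloromethyl)-2-methylpenta-1,4-diene | C=C(C)[C@@H](CCl)C=C | intermediate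
13 | 2-[(1E,3S)-3-(chloromethyl)-4-methylpenta-1,4-dien-1-yl]-4,4,5,5-tetramethyl-1,3,2-dioxaborolane | C=C(C)[C@@H](CCl)/C=C/B1OC(C)(C)C(C)(C)O1 | intermediate
14 | (S)-3-(chloromethyl)-4-methylpent-4-enal | C=C(C)[C@@H](CCl)CC=O | intermediate
15 | (1R,3S)-1-{4-[(tert-butyldimethylsilyl)oxy]-2-methylphenyl}-3-(chloromethyl)-4-methylpent-4-en-1-ol | C=C(C)[C@@H](CCl)C[C@@H](O)c1ccc(O[Si](C)(C)C(C)(C)C)cc1C | intermediate
16 | tert-butyl{4-[(1R,3S)-1-[(tert-butyldimethylsilyl)oxy]-3-(chloromethyl)-4-methylpent-4-en-1-yl]-3-methylphenoxy}dimethylsilane | C=C(C)[C@@H](CCl)C[C@@H](O[Si](C)(C)C(C)(C)C)c1ccc(O[Si](C)(C)C(C)(C)C)cc1C | intermediate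
17 | caesium 4-[(1R,3S)-1-[(tert-butyldimethylsilyl)oxy]-3-(chloromethyl)-4-methylpent-4-en-1-yl]-3-methylphenolate | C=C(C)[C@@H](CCl)C[C@@H](O[Si](C)(C)C(C)(C)C)c1ccc([O-])cc1C.[Cs+] | intermediate
18 | (1R,3S,5R)-1-[(tert-butyldimethylsilyl)oxy]-6-methyl-3-(prop-1-en-2-yl)spiro[4.5]deca-6,9-dien-8-one | C=C(C)[C@@H]1C[C@@H](O[Si](C)(C)C(C)(C)C)[C@@]2(C1)C(C)=CC(=O)C=C2 | intermediate
19 | (1R,3S,5R)-1-hydroxy-6-methyl-3-(prop-1-en-2-yl)spiro[4.5]deca-6,9-dien-8-one | C=C(C)[C@@H]1C[C@@H](O)[C@@]2(C1)C(C)=CC(=O)C=C2 | intermediate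
20 | bis(dimethylaluminium) C1-alkoxide / C8-dienolate of 21 (spiro[4.5]deca-6,8-diene, O1 and O8 each bound to AlMe2, 10-methyl installed) | C=C(C)[C@@H]1C[C@@H](O[Al](C)C)[C@@]2(C1)C(C)=CC(O[Al](C)C)=C[C@H]2C | intermediate
21 | (1R,3S,5R,10R)-1-hydroxy-6,10-dimethyl-3-(prop-1-en-2-yl)spiro[4.5]dec-6-en-8-one | C=C(C)[C@@H]1C[C@@H](O)[C@@]2(C1)C(C)=CC(=O)C[C@H]2C | intermediate
22 | (1R,3S,5R,10R)-6,10-dimethyl-8-oxo-3-(prop-1-en-2-yl)spiro[4.5]dec-6-en-1-yl 2-methylpropanoate | C=C(C)[C@@H]1C[C@@H](OC(=O)C(C)C)[C@@]2(C1)C(C)=CC(=O)C[C@H]2C | intermediate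
23 | (1R,3S,5R,9R,10S)-9-acetoxy-6,10-dimethyl-8-oxo-3-(prop-1-en-2-yl)spiro[4.5]dec-6-en-1-yl 2-methylpropanoate | C=C(C)[C@@H]1C[C@@H](OC(=O)C(C)C)[C@@]2(C1)C(C)=CC(=O)[C@H](OC(C)=O)[C@H]2C | target

## Step count and weak points

Total step count: 12.
Longest linear sequence: 8 steps (1, 2, 3, 8, 9, 10, 11, 12; the paths 5, 6, 7, 8–12 and 4, 6, 7, 8–12 are equally long).

**Step 5 (proposed new method).** Alkenyl Grignard reagents may give poor γ-selectivity or ee in the copper-catalysed SN2′ step. The fallback sets C3 by known conjugate-addition chemistry; it sets out from 11 and comes back at 14, so steps 4, 6 and 7 are not needed. Compound 11 is trapped with B(OMe)3 and worked up with dilute HCl to give prop-1-en-2-ylboronic acid F1. Hayashi–Miyaura conjugate addition of F1 to commercial furan-2(5H)-one (Rh(acac)(C2H4)2, BINAP enantiomer that gives the S product, dioxane/H2O, 100 °C) gives (S)-4-(prop-1-en-2-yl)dihydrofuran-2(3H)-one F2. Aminolysis with MeNHOMe·HCl/AlMe3 opens the lactone to (S)-3-(hydroxymethyl)-N-methoxy-N,4-dimethylpent-4-enamide F3. Appel chlorination (PPh3, CCl4) gives (S)-3-(chloromethyl)-N-methoxy-N,4-dimethylpent-4-enamide F4, and DIBAL-H (THF, −78 °C) reduces F4 to aldehyde 14.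

**Step 8.** Ligand control at C1 may be too weak for this β-branched, enolisable aliphatic aldehyde and the hindered ortho-substituted boronic acid. The fallback sets C1 by ketone reduction instead of by C–C bond formation; it sets out from 6 and 14 and comes back at 15. Ligand-free addition ([Rh(OH)(cod)]2, dioxane/H2O, 40 °C) gives the C1-epimeric mixture (1RS,3S)-1-{4-[(tert-butyldimethylsilyl)oxy]-2-methylphenyl}-3-(chloromethyl)-4-methylpent-4-en-1-ol F5. Dess–Martin periodinane oxidises F5 to (S)-1-{4-[(tert-butyldimethylsilyl)oxy]-2-methylphenyl}-3-(chloromethyl)-4-methylpent-4-en-1-one F6. Corey–Bakshi–Shibata reduction of F6 ((S)-Me-CBS oxazaborolidine, BH3·SMe2, THF, −20 °C) gives the (1R) alcohol 15, which is silylated to 16 as in step 8.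

**Step 10.** The metal alkoxide of dienone 19 could fragment by retro-aldol cleavage of C1–C5 with rearomatisation, or AlMe3 could add 1,2 or to the wrong face. The fallback delivers the methyl carbon through a neutral silicon tether (Stork-type radical cyclisation); it sets out from 19 and comes back at 21. Silylation of 19 with (bromomethyl)chlorodimethylsilane and imidazole (CH2Cl2, 0 °C) gives (1R,3S,5R)-1-{[(bromomethyl)dimethylsilyl]oxy}-6-methyl-3-(prop-1-en-2-yl)spiro[4.5]deca-6,9-dien-8-one F7. Bu3SnH/AIBN (benzene, 80 °C, slow addition) closes the six-membered siloxane by 6-exo radical addition to C10 on the face of C1, giving the cyclic siloxane F8. Protodesilylation of F8 with TBAF (DMF, 60 °C) cleaves the Si–C and Si–O bonds to leave the C10 methyl and the C1 hydroxyl of 21.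

Further compounds

F1 | step 5 | prop-1-en-2-ylboronic acid | C=C(C)B(O)O
F2 | step 5 | (S)-4-(prop-1-en-2-yl)dihydrofuran-2(3H)-one | C=C(C)[C@H]1COC(=O)C1
F3 | step 5 | (S)-3-(hydroxymethyl)-N-methoxy-N,4-dimethylpent-4-enamide | C=C(C)[C@@H](CO)CC(=O)N(C)OC
F4 | step 5 | (S)-3-(chloromethyl)-N-methoxy-N,4-dimethylpent-4-enamide | C=C(C)[C@@H](CCl)CC(=O)N(C)OC
F5 | step 8 | (1RS,3S)-1-{4-[(tert-butyldimethylsilyl)oxy]-2-methylphenyl}-3-(chloromethyl)-4-methylpent-4-en-1-ol | C=C(C)[C@@H](CCl)CC(O)c1ccc(O[Si](C)(C)C(C)(C)C)cc1C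
F6 | step 8 | (S)-1-{4-[(tert-butyldimethylsilyl)oxy]-2-methylphenyl}-3-(chloromethyl)-4-methylpent-4-en-1-one | C=C(C)[C@@H](CCl)CC(=O)c1ccc(O[Si](C)(C)C(C)(C)C)cc1C
F7 | step 10 | (1R,3S,5R)-1-{[(bromomethyl)dimethylsilyl]oxy}-6-methyl-3-(prop-1-en-2-yl)spiro[4.5]deca-6,9-dien-8-one | C=C(C)[C@@H]1C[C@@H](O[Si](C)(C)CBr)[C@@]2(C1)C(C)=CC(=O)C=C2
F8 | step 10 | cyclic siloxane of 21 (O1–SiMe2–CH2–C10 bridge, C8 ketone, C6=C7 alkene) | C=C(C)[C@@H]1C[C@@H](O3)[C@@]2(C1)C(C)=CC(=O)C[C@H]2C[Si]3(C)C
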